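**Retrosynthetic overview**

1. Target 46 ⇐ diacetate 43 by one Lewis-acid cascade (step 24). The enabling feature is that the allylic acetate carbon C5 sits on the quaternary cyclopentane carbon C10, next to the CMe2 carbon C4. The C10–C4 bond shifts to the C5–C6–C7 allyl cation and turns the cyclopentane into ring A; the C10=C5–C6=C7–SiMe3 diene then closes ring B on the C8 ketone, and the 8α-oxygen closes the lactone on the C13 ester.
2. 43 ⇐ aldehyde 40 ⇐ ketone 38, whose C9–C10 bond comes from a Claisen rearrangement of the allyl vinyl ether made from vinyl iodide 29 and allylic alcohol 36 (from enzymatically desymmetrised dione 30).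
3. 29 ⇐ ring C by ring-closing metathesis of enone ester 23 ⇐ Diels-Alder adduct 10 of silyloxydiene 6 with menthyl acetal butenolide 9 (ring D; C13, C14, C18), with C17 set by enolate methylation.
4. Order of ring formation: E (bought) → D (Diels-Alder) → C (metathesis) → A (ring expansion), then B and the lactone in the same step.

Key step: step 24

Remark: triterpenoid numbering of the target is used for all intermediates (ring A C1–C5, C10; ring B C5–C10; ring C C8, C9, C11–C14; ring D C13–C18; ring E C17–C22; C27 = carbonyl carbon on C13; α below, β above the usual drawing). Compounds 35–43 are carried as mixtures at the alkene of 35/36 and at C10 and C5, because these carbons become sp2 in step 24.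

Step 1
Reactants: 1 4,4-dimethylcyclohexanone; 2 ethynylmagnesium bromide
Product: 3 1-ethynyl-4,4-dimethylcyclohexan-1-ol
Conditions: HC≡CMgBr, THF, 0 °C to rt; aq NH4Cl
Reagents that add atoms: ethynylmagnesium bromide, C#C[Mg]Br
Why: 1,2-addition of an alkynyl Grignard reagent to an unhindered ketone; no stereocentre is formed.

Step 2
Reactants: 3 1-ethynyl-4,4-dimethylcyclohexan-1-ol
Product: 4 1-(4,4-dimethylcyclohex-1-en-1-yl)ethan-1-one
Conditions: HCO2H (90%), 100 °C
Reagents that add atoms: none
Why: Rupe rearrangement of a tertiary ethynyl carbinol to the conjugated methyl ketone; the ring is symmetric, so only one enone can form.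

Step 3
Reactants: 4 1-(4,4-dimethylcyclohex-1-en-1-yl)ethan-1-one; 5 tert-butyldimethylsilyl trifluoromethanesulfonate
Product: 6 tert-butyl{[1-(4,4-dimethylcyclohex-1-en-1-yl)ethenyl]oxy}dimethylsilane
Conditions: TBSOTf, Et3N, CH2Cl2, 0 °C
Reagents that add atoms: tert-butyldimethylsilyl trifluoromethanesulfonate, CC(C)(C)[Si](C)(C)OS(=O)(=O)C(F)(F)F
Why: kinetic silyl enol ether formation at the methyl group should give the cross-conjugated 2-silyloxy-1,3-diene (C15=C16–C17=C18).

Step 4
Reactants: 7 5-hydroxy-4-methylfuran-2(5H)-one; 8 (1S,2R,5S)-(+)-menthol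
Product: 9 (5S)-5-[(1S,2R,5S)-menthyloxy]-4-methylfuran-2(5H)-one
Conditions: camphorsulfonic acid (cat.), toluene, reflux, Dean-Stark; separation of the (5S) epimer, the (5R) epimer re-equilibrated with acid
Reagents that add atoms: (1S,2R,5S)-(+)-menthol, CC(C)[C@H]1CC[C@H](C)C[C@@H]1O
Why: acid-catalysed acetalisation of the pseudo-acid; the acetal carbon (later C8) epimerises under acid, so the unwanted epimer can be recycled.

Step 5
Reactants: 6 silyloxydiene; 9 menthyloxybutenolide
Product: 10 Diels-Alder adduct (rings D and E with cis-fused γ-lactone acetal; C16 silyl enol ether; 13β-H; 14β-CH3; 18β-H)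
Conditions: toluene, BHT (cat.), 140 °C, sealed tube
Reagents that add atoms: none
Why: Diels-Alder reaction in which the silyloxy-activated CH2 terminus (C15) bonds to the β-carbon C14 of the butenolide; addition anti to the menthyloxy group fixes the absolute configuration, and the endo transition state places 13-H, 14-CH3 and 18-H on one face.

Step 6
Reactants: 10 Diels-Alder adduct; 11 iodomethane
Product: 12 17β-methyl C16 ketone (lactone acetal)
Conditions: benzyltrimethylammonium fluoride, MeI, 4 Å sieves, THF, 0 °C to rt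
Reagents that add atoms: iodomethane, CI
Why: fluoride releases the regiospecific C16/C17 enolate, which is C-methylated at the ring-fusion carbon; methyl should enter cis to 18-H (as in alkylation of 1-decalone ring-fusion enolates), because the α face is screened by the lactone carbonyl.

Step 7
Reactants: 12 C16 ketone; 13 N-phenylbis(trifluoromethanesulfonimide)
Product: 14 C15=C16 enol triflate
Conditions: KN(SiMe3)2, THF, −78 °C; PhNTf2; aq NH4Cl
Reagents that add atoms: N-phenylbis(trifluoromethanesulfonimide), O=S(=O)(N(c1ccccc1)S(=O)(=O)C(F)(F)F)C(F)(F)F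
Why: enolate triflation; C17 is quaternary, so the ketone can only enolise toward C15, and the ketone α-protons are more acidic than the lactone 13-H.

Step 8
Reactants: 14 enol triflate
Product: 15 saturated ring D/E lactone acetal
Conditions: H2 (4 atm), PtO2, Na2CO3, EtOAc–EtOH, rt
Reagents that add atoms: none
Why: hydrogenolysis of an enol triflate over platinum removes the C16 oxygen and saturates C15–C16; no stereocentre is touched.

Step 9
Reactants: 15 lactone acetal; 16 allyl bromide
Product: 17 13β-allyl lactone acetal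
Conditions: LiN(i-Pr)2, THF–DMPU, −78 °C; allyl bromide, to −20 °C
Reagents that add atoms: allyl bromide, C=CCBr
Why: alkylation of the ring-fusion lactone enolate on the convex face keeps the lactone cis-fused, so the allyl group (C12, C11) ends up cis to 14-CH3 and C27 is α.

Step 10
Reactants: 17 13β-allyl lactone acetal; 18 water
Product: 19 lactol (8-hydroxy γ-lactone)
Conditions: CF3CO2H–H2O (4:1), 40 °C
Reagents that add atoms: water, O
Why: acid hydrolysis of the menthyl acetal; the auxiliary is released and can be recovered.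

Step 11
Reactants: 19 lactol; 11 iodomethane
Product: 20 aldehyde methyl ester (14-CHO, 13α-CO2CH3, 13β-allyl)
Conditions: K2CO3, MeI, DMF, rt
Reagents that add atoms: iodomethane, CI
Why: base opens the pseudo-acid to the aldehyde carboxylate, which is O-alkylated to the normal methyl ester; the aldehyde has no α-hydrogen.

Step 12
Reactants: 20 aldehyde methyl ester; 21 isopropenylmagnesium bromide
Product: 23 isopropenyl ketone ester (C8 ketone carrying C9 with its methyl), via allylic alcohol 22 (not isolated)
Conditions: CH2=C(CH3)MgBr, THF, −78 °C; AcOH quench; then Dess-Martin periodinane, NaHCO3, CH2Cl2, rt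
Reagents that add atoms: isopropenylmagnesium bromide, CC(=C)[Mg]Br
Why: Grignard addition to the aldehyde in preference to the neopentyl ester, followed by oxidation of the allylic alcohol, which removes the C8 stereocentre.

Step 13
Reactants: 23 isopropenyl ketone ester
Product: 24 ring C enone (C8 ketone, C9=C11)
Conditions: second-generation Grubbs catalyst (5 mol %), toluene, 80 °C
Reagents that add atoms: none
Why: ring-closing metathesis between the 1,1-disubstituted enone alkene and the allyl group closes ring C trans-fused to ring D, since both arms are equatorial on ring D.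

Step 14
Reactants: 24 ring C enone
Product: 25 tricyclic ketone (C9 epimers)
Conditions: H2 (1 atm), Pd/C, EtOAc, rt
Reagents that add atoms: none
Why: hydrogenation of the enone C=C; the C9 configuration is irrelevant because C9 becomes sp2 again in step 15.

Step 15
Reactants: 25 tricyclic ketone; 26 hydrazine hydrate; 27 iodine
Product: 29 vinyl iodide (8-iodo, C8=C9), via hydrazone 28 (not isolated)
Conditions: N2H4·H2O, Et3N, EtOH, 80 °C; then I2, tetramethylguanidine, THF, 0 °C
Reagents that add atoms: iodine, II
Why: Barton vinyl iodide synthesis; only C9 carries a hydrogen next to C8, so a single tetrasubstituted vinyl iodide should form, and the neopentyl ester should resist hydrazinolysis.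

Step 16
Reactants: 30 2,2-dimethylcyclopentane-1,3-dione
Product: 31 (S)-3-hydroxy-2,2-dimethylcyclopentan-1-one
Conditions: ketoreductase (S-selective), NADP+ (cat.), i-PrOH, phosphate buffer pH 7, 30 °C
Reagents that add atoms: none
Why: enzymatic desymmetrising reduction of a prochiral 1,3-diketone sets the future C3 as S under enzyme control.

Step 17
Reactants: 31 (S)-3-hydroxy-2,2-dimethylcyclopentan-1-one; 32 acetic anhydride
Product: 33 (1S)-2,2-dimethyl-3-oxocyclopentyl acetate
Conditions: Ac2O, pyridine, DMAP (cat.), CH2Cl2, rt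
Reagents that add atoms: acetic anhydride, CC(=O)OC(C)=O
Why: acetylation protects the β-hydroxy ketone against retro-aldol cleavage in the basic olefination.

Step 18
Reactants: 33 keto acetate; 34 triethyl phosphonoacetate
Product: 35 ethyl 2-[(3S)-3-acetoxy-2,2-dimethylcyclopentylidene]acetate (E/Z mixture)
Conditions: NaH, (EtO)2P(O)CH2CO2Et, THF, 0 to 65 °C
Reagents that add atoms: triethyl phosphonoacetate, CCOC(=O)CP(=O)(OCC)OCC
Why: Horner-Wadsworth-Emmons olefination of the C10 ketone; the alkene geometry need not be controlled.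

Step 19
Reactants: 35 enoate
Product: 36 (1S)-3-(2-hydroxyethylidene)-2,2-dimethylcyclopentan-1-ol (E/Z mixture)
Conditions: i-Bu2AlH (5 equiv), CH2Cl2, −78 to 0 °C; Rochelle salt
Reagents that add atoms: none
Why: hydride reduction converts the enoate into the allylic alcohol and removes the acetate in the same operation.

Step 20
Reactants: 29 vinyl iodide; 36 allylic alcohol
Product: 38 Claisen ketone (C8 ketone; C9 quaternary with 9β-CH3 and C10; C10 carries vinyl and the cyclopentane), via allyl vinyl ether 37 (not isolated)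
Conditions: CuI (10 mol %), 3,4,7,8-tetramethyl-1,10-phenanthroline (20 mol %), Cs2CO3, o-xylene, 130 °C
Reagents that add atoms: none
Why: copper-catalysed Ullmann-type C–O coupling of the vinyl iodide with the primary allylic hydroxyl gives the allyl vinyl ether, which undergoes Claisen rearrangement; the allyl unit should reach C9 from the α face, anti to the axial 14β-methyl, so 9-CH3 is β.

Step 21
Reactants: 38 Claisen ketone; 39 ozone
Product: 40 aldehyde (C5 formyl group on C10)
Conditions: O3, CH2Cl2–MeOH, −78 °C; Me2S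
Reagents that add atoms: ozone, [O-][O+]=O
Why: ozonolysis of the only alkene; the resulting keto aldehyde has no enolisable position.

Step 22
Reactants: 40 aldehyde; 41 (E)-(2-bromoethenyl)trimethylsilane
Product: 42 diol (C5 carbinol carrying the (E)-2-silylvinyl group C6=C7; free 3-OH)
Conditions: 41, t-BuLi, Et2O, −78 °C; then 40, THF, −78 °C; aq NH4Cl
Reagents that add atoms: (E)-(2-bromoethenyl)trimethylsilane (as its lithium reagent), C[Si](C)(C)/C=C/Br
Why: 1,2-addition of the alkenyllithium to the aldehyde in preference to the fully substituted C8 ketone and the ester; both C5 epimers are used.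

Step 23
Reactants: 42 diol; 32 acetic anhydride
Product: 43 diacetate (3-OAc and allylic 5-OAc)
Conditions: Ac2O, Et3N, DMAP, CH2Cl2, rt
Reagents that add atoms: acetic anhydride, CC(=O)OC(C)=O
Why: acylation installs the final 3-acetate and turns the C5 hydroxyl into a leaving group.

Step 24
Reactants: 43 diacetate
Product: 46 target lactone (3β-acetoxy-5(10),6-diene 27,8α-olide), via silyl diene ketone 44 (not isolated), via dienyl hydroxy ester 45 (not isolated)
Conditions: Sc(OTf)3 (10 mol %), CH2Cl2, −20 °C to rt
Reagents that add atoms: none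
Why: Proposed new method: Lewis-acid ionisation of the allylic acetate gives the C5–C6–C7 allyl cation on the quaternary cyclopentane carbon C10; the C10–C4 bond then shifts to C5 (Wagner-Meerwein ring expansion, so ring A forms by a 1,2-shift and not by a closure) and loss of H5 gives silyl diene 44, the closest known reaction types being the acid-promoted ring expansion of cyclopentylcarbinyl cations and the vinylsilane-terminated Prins cyclisation. Because C10=C5 now lies in ring A, C6–C7 is held cis to C9, and the silylated terminus C7 attacks the scandium-activated C8 ketone (ring B, 6-endo-trig at the diene with the carbonyl oxygen exocyclic). The resulting β-silyl allyl cation loses Me3Si+ rather than a proton, which fixes the diene as C5=C10/C6=C7. The 8α-alkoxide then closes on the axial C13 ester (5-exo-trig acyl substitution) to the lactone. The only new stereocentre, C8, is set by attack on the ketone face anti to the axial 13α-ester, which also gives the trans B/C fusion; only this epimer can lactonise, and since the C8–O bond of 45 is doubly allylic a wrong epimer can re-ionise and be drained. The step needs C4 to migrate rather than C1 or C9 (tertiary carbon in a strained ring versus a primary carbon and a carbon deactivated by the adjacent carbonyl) and needs the silyl group to direct the last elimination; the C5 and C10 configurations and the alkene geometry of 36 are erased.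

**Compound list**

1 | 4,4-dimethylcyclohexanone | O=C1CCC(C)(C)CC1 | starting material
2 | ethynylmagnesium bromide | C#C[Mg]Br | starting material
3 | 1-ethynyl-4,4-dimethylcyclohexan-1-ol | C#CC1(O)CCC(C)(C)CC1 | intermediate
4 | 1-(4,4-dimethylcyclohex-1-en-1-yl)ethan-1-one | CC(=O)C1=CCC(C)(C)CC1 | intermediate
5 | tert-butyldimethylsilyl trifluoromethanesulfonate | CC(C)(C)[Si](C)(C)OS(=O)(=O)C(F)(F)F | starting material
6 | tert-butyl{[1-(4,4-dimethylcyclohex-1-en-1-yl)ethenyl]oxy}dimethylsilane | C=C(O[Si](C)(C)C(C)(C)C)C1=CCC(C)(C)CC1 | intermediate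
7 | 5-hydroxy-4-methylfuran-2(5H)-one | CC1=CC(=O)OC1O | starting material
8 | (1S,2R,5S)-(+)-menthol | CC(C)[C@H]1CC[C@H](C)C[C@@H]1O | starting material
9 | (5S)-5-[(1S,2R,5S)-menthyloxy]-4-methylfuran-2(5H)-one | CC1=CC(=O)O[C@@H]1O[C@H]2C[C@@H](C)CC[C@@H]2C(C)C | intermediate
10 | Diels-Alder adduct: rings D/E, cis-fused γ-lactone menthyl acetal, C16 silyl enol ether | O=C1O[C@H](O[C@H]2C[C@@H](C)CC[C@@H]2C(C)C)[C@@]3(C)CC(O[Si](C)(C)C(C)(C)C)=C4CCC(C)(C)C[C@H]4[C@@H]13 | intermediate
11 | iodomethane | CI | starting material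
12 | 17β-methyl C16 ketone lactone acetal | O=C1O[C@H](O[C@H]2C[C@@H](C)CC[C@@H]2C(C)C)[C@@]3(C)CC(=O)[C@@]4(C)CCC(C)(C)C[C@H]4[C@@H]13 | intermediate
13 | N-phenylbis(trifluoromethanesulfonimide) | O=S(=O)(N(c1ccccc1)S(=O)(=O)C(F)(F)F)C(F)(F)F | starting material
14 | C15=C16 enol triflate | O=C1O[C@H](O[C@H]2C[C@@H](C)CC[C@@H]2C(C)C)[C@@]3(C)C=C(OS(=O)(=O)C(F)(F)F)[C@@]4(C)CCC(C)(C)C[C@H]4[C@@H]13 | intermediate
15 | saturated ring D/E lactone acetal | O=C1O[C@H](O[C@H]2C[C@@H](C)CC[C@@H]2C(C)C)[C@@]3(C)CC[C@@]4(C)CCC(C)(C)C[C@H]4[C@@H]13 | intermediate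
16 | allyl bromide | C=CCBr | starting material
17 | 13β-allyl lactone acetal | O=C1O[C@H](O[C@H]2C[C@@H](C)CC[C@@H]2C(C)C)[C@@]3(C)CC[C@@]4(C)CCC(C)(C)C[C@H]4[C@@]13CC=C | intermediate
18 | water | O | starting material
19 | lactol (8-hydroxy γ-lactone, C8 epimers) | O=C1OC(O)[C@@]2(C)CC[C@@]3(C)CCC(C)(C)C[C@H]3[C@@]12CC=C | intermediate
20 | aldehyde methyl ester (14-CHO, 13α-CO2CH3, 13β-allyl) | O=C[C@@]1(C)CC[C@@]2(C)CCC(C)(C)C[C@H]2[C@@]1(CC=C)C(=O)OC | intermediate
21 | isopropenylmagnesium bromide | CC(=C)[Mg]Br | starting material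
22 | C8 allylic alcohol (epimers) | OC(C(C)=C)[C@@]1(C)CC[C@@]2(C)CCC(C)(C)C[C@H]2[C@@]1(CC=C)C(=O)OC | intermediate
23 | isopropenyl ketone ester | O=C(C(C)=C)[C@@]1(C)CC[C@@]2(C)CCC(C)(C)C[C@H]2[C@@]1(CC=C)C(=O)OC | intermediate
24 | ring C enone (C8 ketone, C9=C11) | CC1=CC[C@@]2(C(=O)OC)[C@@H]3CC(C)(C)CC[C@]3(C)CC[C@]2(C)C1=O | intermediate
25 | tricyclic ketone (C9 epimers) | CC1CC[C@@]2(C(=O)OC)[C@@H]3CC(C)(C)CC[C@]3(C)CC[C@]2(C)C1=O | intermediate
26 | hydrazine hydrate | NN.O | starting material
27 | iodine | II | starting material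
28 | C8 hydrazone | CC1CC[C@@]2(C(=O)OC)[C@@H]3CC(C)(C)CC[C@]3(C)CC[C@]2(C)C1=NN | intermediate
29 | vinyl iodide (8-iodo, C8=C9) | CC=1CC[C@@]2(C(=O)OC)[C@@H]3CC(C)(C)CC[C@]3(C)CC[C@]2(C)C=1I | intermediate
30 | 2,2-dimethylcyclopentane-1,3-dione | CC1(C)C(=O)CCC1=O | starting material
31 | (S)-3-hydroxy-2,2-dimethylcyclopentan-1-one | CC1(C)[C@@H](O)CCC1=O | intermediate
32 | acetic anhydride | CC(=O)OC(C)=O | starting material
33 | (1S)-2,2-dimethyl-3-oxocyclopentyl acetate | CC(=O)O[C@H]1CCC(=O)C1(C)C | intermediate
34 | triethyl phosphonoacetate | CCOC(=O)CP(=O)(OCC)OCC | starting material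
35 | ethyl 2-[(3S)-3-acetoxy-2,2-dimethylcyclopentylidene]acetate (E/Z) | CCOC(=O)C=C1CC[C@H](OC(C)=O)C1(C)C | intermediate
36 | (1S)-3-(2-hydroxyethylidene)-2,2-dimethylcyclopentan-1-ol (E/Z) | OCC=C1CC[C@H](O)C1(C)C | intermediate
37 | allyl vinyl ether of 29 and 36 | CC=1CC[C@@]2(C(=O)OC)[C@@H]3CC(C)(C)CC[C@]3(C)CC[C@]2(C)C=1OCC=C4CC[C@H](O)C4(C)C | intermediate
38 | Claisen ketone (9β-CH3; C10 vinyl; C10 epimers) | C[C@@]1(C2(C=C)CC[C@H](O)C2(C)C)CC[C@@]3(C(=O)OC)[C@@H]4CC(C)(C)CC[C@]4(C)CC[C@]3(C)C1=O | intermediate
39 | ozone | [O-][O+]=O | starting material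
40 | aldehyde (C5 formyl on C10) | C[C@@]1(C2(C=O)CC[C@H](O)C2(C)C)CC[C@@]3(C(=O)OC)[C@@H]4CC(C)(C)CC[C@]4(C)CC[C@]3(C)C1=O | intermediate
41 | (E)-(2-bromoethenyl)trimethylsilane | C[Si](C)(C)/C=C/Br | starting material
42 | diol with (E)-silylvinyl carbinol (C5 and C10 epimers) | C[C@@]1(C2(C(O)/C=C/[Si](C)(C)C)CC[C@H](O)C2(C)C)CC[C@@]3(C(=O)OC)[C@@H]4CC(C)(C)CC[C@]4(C)CC[C@]3(C)C1=O | intermediate
43 | diacetate (C5 and C10 epimers) | C[C@@]1(C2(C(OC(C)=O)/C=C/[Si](C)(C)C)CC[C@H](OC(C)=O)C2(C)C)CC[C@@]3(C(=O)OC)[C@@H]4CC(C)(C)CC[C@]4(C)CC[C@]3(C)C1=O | intermediate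
44 | silyl diene ketone (ring A formed; C10=C5–C6=C7–SiMe3) | CC(=O)O[C@H]1CCC(=C(/C=C/[Si](C)(C)C)C1(C)C)[C@]2(C)CC[C@@]3(C(=O)OC)[C@@H]4CC(C)(C)CC[C@]4(C)CC[C@]3(C)C2=O | intermediate
45 | dienyl hydroxy ester (8α-OH, 13α-CO2CH3) | CC(=O)O[C@H]1CCC2=C(C=C[C@]3(O)[C@@]4(C)CC[C@@]5(C)CCC(C)(C)C[C@H]5[C@]4(C(=O)OC)CC[C@@]23C)C1(C)C | intermediate
46 | target: 3β-acetoxy-D:B-friedooleana-5(10),6-dien-27-oic acid 27,8α-lactone | CC(=O)O[C@H]1CCC2=C(C=C[C@@]34OC(=O)[C@]5(CC[C@@]23C)[C@@H]2CC(C)(C)CC[C@]2(C)CC[C@]45C)C1(C)C | target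

**Step count and risks**

Total step count: 24. Longest linear sequence: 19 steps (steps 1–3, 5–15, 20–24).

Steps most likely to fail:

1. Step 24 (proposed cascade). The sequence may be interrupted: the first allyl cation can be captured reversibly by the C8 carbonyl oxygen, the silyl diene can be protodesilylated before it cyclises, or ring B can close before the shift, in which case the migration depends on the C10 configuration. Fallback: a stepwise route from 38 that closes ring B by metathesis before the ring expansion. CH2=CHCH2MgBr (THF, −78 °C to rt) adds to the C8 ketone anti to the axial ester and the 8α-alkoxide lactonises to the allyl vinyl lactone alcohol F1. Ac2O/DMAP gives the acetate F2. Ring-closing metathesis (second-generation Grubbs catalyst) gives the spiro cyclohexene F3 (C5=C6). Wohl-Ziegler bromination (N-bromosuccinimide, AIBN) gives the allylic bromide F4 (allylic isomers behave alike). AgOTf with 2,6-di-tert-butyl-4-methylpyridine in CH2Cl2 ionises F4 to the spiro allyl cation; shift of C4 from C10 to C5 and loss of H5 (silver-assisted solvolysis with Wagner-Meerwein shift) gives 46. This sequence is run on the C10 epimer in which C4 is pseudo-axial on ring B.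

2. Step 20. Oxidative addition and C–O coupling at the tetrasubstituted, doubly neopentyl vinyl iodide may be too slow, so that reduction of the iodide and decomposition of the allylic alcohol compete. Fallback: from 25, HC(OMe)3 and TsOH give the methyl enol ether F5; heating F5 with 36 and catalytic propionic acid in xylene (enol ether exchange, then Claisen rearrangement) returns to 38.

3. Step 5. The β,β-disubstituted butenolide may react too slowly, so that the silyloxydiene is lost by desilylation or polymerisation and endo selectivity erodes at the high temperature needed. Fallback: from 4 and 9, the lithium dienolate of 4 (LiN(i-Pr)2, THF, −78 °C) adds to C14 of 9 anti to the menthyloxy group and the lactone enolate closes ring D on the enone (double Michael annulation) to give keto lactone F6; methylation of the more substituted enolate (NaH, MeI) at C17 returns to 12.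

Further compounds
F1 | step 24 | allyl vinyl lactone alcohol (8β-allyl, 27,8α-lactone, C10 vinyl, 3-OH) | C=CC[C@@]12OC(=O)[C@]3(CC[C@@]1(C)C4(C=C)CC[C@H](O)C4(C)C)[C@@H]5CC(C)(C)CC[C@]5(C)CC[C@]23C
F2 | step 24 | acetate of F1 | C=CC[C@@]12OC(=O)[C@]3(CC[C@@]1(C)C4(C=C)CC[C@H](OC(C)=O)C4(C)C)[C@@H]5CC(C)(C)CC[C@]5(C)CC[C@]23C
F3 | step 24 | spiro cyclohexene (ring B with C5=C6, spiro C10) | CC(=O)O[C@H]1CCC2(C=CC[C@@]34OC(=O)[C@]5(CC[C@@]23C)[C@@H]6CC(C)(C)CC[C@]6(C)CC[C@]45C)C1(C)C
F4 | step 24 | allylic bromide (7-bromo, C5=C6) | CC(=O)O[C@H]1CCC2(C=CC(Br)[C@@]34OC(=O)[C@]5(CC[C@@]23C)[C@@H]6CC(C)(C)CC[C@]6(C)CC[C@]45C)C1(C)C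
F5 | step 20 | methyl enol ether of 25 (8-methoxy, C8=C9) | CC=1CC[C@@]2(C(=O)OC)[C@@H]3CC(C)(C)CC[C@]3(C)CC[C@]2(C)C=1OC
F6 | step 5 | keto lactone acetal (C16 ketone, 17-H) | O=C1O[C@H](O[C@H]2C[C@@H](C)CC[C@@H]2C(C)C)[C@@]3(C)CC(=O)C4CCC(C)(C)C[C@H]4[C@@H]13
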